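**Plan**

- Numbering: cyclohexene C-1 (bears CH3) round to C-6 (CH2), ketone carbon C-8; ring B is the dihydroxyphenyl on C-3 that also carries the flavonol. Enabling feature: C-3 (ring B) and C-4 (C-8) are neighbours, so an ortho oxygen of ring B can be tied to C-8 as a lactone. This gives a coumarin whose alkene is C-3=C-4, and a removable ester on C-4 makes it a chelating, electron-poor dienophile.
- Cuts, in retrosynthetic order: the O–C and C=C bonds of the flavonol pyranone (Algar–Flynn–Oyamada, Claisen–Schmidt); the C-8–aryl bond (aryllithium on the lactone); then C-2–C-3 and C-4–C-5 together (Diels–Alder of the coumarin with a 1-silyl-2-methyl-4-aryl diene).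
- Forward order of rings: coumarin pyranone, then the cyclohexene by [4+2] cycloaddition, lactone opened to ketone and phenol, flavonol pyranone last. Silicon leaves in the final step with allylic shift of the alkene to C-1=C-2.
- Stereochemistry: C-3 and C-5 (cis) come from the endo, ligand-controlled cycloaddition. C-4 is set afterwards by base equilibration to the trans,trans ketone. The silicon-bearing C-2 centre is temporary.

Key step: step 6

Remark: the bis(oxazoline) antipode is taken to be the one whose Cu(OTf)2 chelate of 10 leaves open the face that is Si at the coumarin β-carbon, and (S,S) is written for it; Ar = 2,4-bis(methoxymethoxy)phenyl, MOM = CH2OCH3, t-Bu-box = 2,2'-(propane-2,2-diyl)bis(4-tert-butyl-4,5-dihydrooxazole), and C-n always means the cyclohexene numbering of the plan.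

Step 1
Reactants: 1 2,4-dihydroxybenzaldehyde
Product: 2 2,4-bis(methoxymethoxy)benzaldehyde
Conditions: MOMCl, i-Pr2NEt, CH2Cl2, 0 → 40 °C
Reagents that add atoms: chloromethyl methyl ether, COCCl
Why: Base-mediated O-alkylation (MOM ether formation) protects both phenols, the excess of reagent and gentle warming taking care of the hydrogen-bonded 2-OH.

Step 2
Reactants: 2 2,4-bis(methoxymethoxy)benzaldehyde
Product: 3 1-[(E)-2-iodoethenyl]-2,4-bis(methoxymethoxy)benzene
Conditions: CrCl2, CHI3, THF, 0 °C → rt
Reagents that add atoms: iodoform, IC(I)I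
Why: Takai iodo-olefination, in which the geminal dichromium species formed from CHI3 and CrCl2 adds to the aldehyde and eliminates to the alkenyl iodide, is reliably E-selective for aryl aldehydes.

Step 3
Reactants: 4 trimethyl(prop-1-yn-1-yl)silane; 3 1-[(E)-2-iodoethenyl]-2,4-bis(methoxymethoxy)benzene
Product: 6 [(1E,3E)-4-Ar-2-methylbuta-1,3-dien-1-yl]trimethylsilane, via alkenylborane 5 (not isolated)
Conditions: 4, 9-BBN-H, THF, 0 °C → rt; then 3, Pd(PPh3)4 (5 mol%), aq. NaOH, THF, 65 °C
Reagents that add atoms: none
Why: Syn hydroboration of the 1-silylalkyne with the bulky borane places boron on the methyl-bearing carbon (β to silicon) and hydrogen on the silylated one, and Suzuki–Miyaura coupling of the resulting B-alkenyl-9-BBN with the alkenyl iodide under zerovalent palladium keeps the geometry of both partners, so the diene should be 1E,3E.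

Step 4
Reactants: 7 2,6-dihydroxybenzaldehyde; 8 dimethyl malonate
Product: 9 methyl 5-hydroxy-2-oxo-2H-chromene-3-carboxylate
Conditions: piperidine (cat.), AcOH (cat.), MeOH, reflux
Reagents that add atoms: none
Why: Knoevenagel condensation of the malonate with the aldehyde followed by transesterification onto one of the two equivalent ortho hydroxyls closes the pyranone ring (standard coumarin-3-carboxylate synthesis) and leaves the other hydroxyl at position 5 of the coumarin.

Step 5
Reactants: 9 methyl 5-hydroxy-2-oxo-2H-chromene-3-carboxylate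
Product: 10 methyl 5-(methoxymethoxy)-2-oxo-2H-chromene-3-carboxylate
Conditions: MOMCl, i-Pr2NEt, CH2Cl2, 0 °C → rt
Reagents that add atoms: chloromethyl methyl ether, COCCl
Why: O-Alkylation of the remaining phenol (MOM ether formation) with a hindered amine base that does not add to the electron-poor coumarin.

Step 6
Reactants: 6 [(1E,3E)-4-Ar-2-methylbuta-1,3-dien-1-yl]trimethylsilane; 10 methyl 5-(methoxymethoxy)-2-oxo-2H-chromene-3-carboxylate
Product: 11 methyl 7-Ar-1-(methoxymethoxy)-9-methyl-6-oxo-10-(trimethylsilyl)-6a,7,10,10a-tetrahydro-6H-benzo[c]chromene-6a-carboxylate (one face: SiMe3 at C-2 / ring B at C-3 / lactone C=O at C-4 / Ar at C-5; other face: CO2Me at C-4)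
Conditions: Cu(OTf)2 (10 mol%), (S,S)-t-Bu-box (11 mol%), 4 Å MS, CH2Cl2, −40 → 0 °C
Reagents that add atoms: none
Why: Proposed new method: the lactone and ester carbonyls of 10 should bind the divalent copper of the Cu(OTf)2/bis(oxazoline) complex as a six-membered chelate, which lowers the LUMO of the coumarin alkene and screens one of its faces, so that diene 6 adds in a concerted, asynchronous, suprafacial [4+2] cycloaddition that starts at the coumarin β-carbon; the closest known reactions are thermal and Lewis-acid-promoted Diels–Alder reactions of coumarin-3-carboxylates with isoprene-type dienes and Cu(OTf)2/bis(oxazoline)-catalysed enantioselective additions to coumarin-3-carboxylates and alkylidene malonates. The cyclohexene ring closes by intermolecular [4+2] cycloaddition that forms C-2–C-3 and C-4–C-5 and leaves the alkene at C-1=C-6, cis-fused to the lactone. The regiochemistry needed, silylated terminus to the β-carbon, is secured by the diene itself: that terminus is remote from the aryl group and next to the methyl group, so it has the largest HOMO coefficient, and the positive charge that builds up at C-1 is β to silicon. C-3 and C-4 keep the cis geometry of the coumarin alkene, and C-2 and C-5 are cis to each other because both diene double bonds are E. The endo transition state with the lactone ring under the diene, the usual preference of a ring carbonyl over an acyclic ester in 2-alkoxycarbonyl cycloalkenones and quinones, places silicon and the C-5 aryl on the same face as ring B and the lactone carbonyl, and it is this selectivity that fixes the cis relation of C-3 and C-5. The absolute configuration of the four new centres comes from the ligand, which must leave open the face that is Si at the β-carbon (C-3).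

Step 7
Reactants: 11 methyl ester cycloadduct
Product: 12 7-Ar-1-(methoxymethoxy)-9-methyl-10-(trimethylsilyl)-6a,7,10,10a-tetrahydro-6H-benzo[c]chromen-6-one (all-cis: SiMe3 / ring B / lactone C=O / Ar on one face)
Conditions: LiCl, H2O, DMSO, 140 °C
Reagents that add atoms: none
Why: Krapcho dealkoxycarbonylation: chloride demethylates the ester by SN2 attack, the malonate-type carboxylate loses CO2 and the lactone enolate is protonated at C-4 from the face opposite the C-5 aryl and the silyl group, which should leave the all-cis lactone (a trans-fused epimer, if formed, converges in step 10).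

Step 8
Reactants: 13 4-bromobenzene-1,3-diol
Product: 14 1-bromo-2,4-bis(methoxymethoxy)benzene
Conditions: MOMCl, i-Pr2NEt, CH2Cl2, 0 °C → rt
Reagents that add atoms: chloromethyl methyl ether, COCCl
Why: O-Alkylation of both phenols (MOM ether formation) gives the base-stable, acid-labile protection that the aryllithium and the later steps need.

Step 9
Reactants: 14 1-bromo-2,4-bis(methoxymethoxy)benzene; 12 all-cis lactone
Product: 17 Ar{2-Ar-6-[2-hydroxy-6-(methoxymethoxy)phenyl]-4-methyl-5-(trimethylsilyl)cyclohex-3-en-1-yl}methanone (all-cis), via aryllithium 15 (not isolated), via lithium hemiketalate 16 (not isolated)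
Conditions: 14, n-BuLi, THF, −78 °C; then 12, −78 °C; aq. NH4Cl
Reagents that add atoms: none
Why: Bromine–lithium exchange gives the aryllithium, which adds once to the aryl ester carbonyl of the lactone (nucleophilic acyl substitution); the hindered cyclic lithium hemiketal persists at −78 °C, which guards against a second addition, and opens on protonation to the C-8 ketone and the free ring B phenol without touching C-3, C-4 or C-5.

Step 10
Reactants: 17 all-cis keto phenol
Product: 18 the C-4 epimer of 17 (acyl group trans to both aryl groups; SiMe3 still cis to ring B)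
Conditions: DBU, PhMe, 80 °C
Reagents that add atoms: none
Why: Base-mediated enolisation and reprotonation (epimerisation) at C-4, the only enolisable position, should move the acyl group trans to both neighbouring aryl groups because this relieves the 1,3-diaxial strain of the all-cis array, so C-4 is set under thermodynamic control.

Step 11
Reactants: 18 trans,trans keto phenol
Product: 19 3-[6-(Ar-carbonyl)-5-Ar-3-methyl-2-(trimethylsilyl)cyclohex-3-en-1-yl]-2-hydroxy-4-(methoxymethoxy)benzaldehyde (ring configuration of 18)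
Conditions: MgCl2, Et3N, (CH2O)n, MeCN, 80 °C
Reagents that add atoms: paraformaldehyde (as formaldehyde), C=O
Why: Magnesium-phenoxide-directed ortho-formylation (Casnati–Skattebøl reaction) delivers formaldehyde to the single free position ortho to the phenol and a second formaldehyde oxidises the benzylic alkoxide by hydride transfer; the choice of position is not critical, since the two positions para to the ring B oxygens become equivalent once both oxygens are free.

Step 12
Reactants: 19 salicylaldehyde
Product: 20 3-[6-(Ar-carbonyl)-5-Ar-3-methyl-2-(trimethylsilyl)cyclohex-3-en-1-yl]-2,4-bis(methoxymethoxy)benzaldehyde (ring configuration of 18)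
Conditions: MOMCl, i-Pr2NEt, CH2Cl2, 0 → 40 °C
Reagents that add atoms: chloromethyl methyl ether, COCCl
Why: O-Alkylation of the salicylaldehyde-type phenol (MOM ether formation), needed so that the aldehyde is not deactivated as a phenoxide in the condensation that follows.

Step 13
Reactants: 21 1-(2,4-dihydroxyphenyl)ethan-1-one
Product: 22 1-[2-hydroxy-4-(methoxymethoxy)phenyl]ethan-1-one
Conditions: MOMCl, K2CO3, acetone, rt
Reagents that add atoms: chloromethyl methyl ether, COCCl
Why: Selective O-alkylation of the 4-OH with a weak base (MOM ether formation), the 2-OH being held in a hydrogen bond to the ketone and kept free for the later ring closure.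

Step 14
Reactants: 20 aldehyde; 22 1-[2-hydroxy-4-(methoxymethoxy)phenyl]ethan-1-one
Product: 23 (2E)-3-{3-[6-(Ar-carbonyl)-5-Ar-3-methyl-2-(trimethylsilyl)cyclohex-3-en-1-yl]-2,4-bis(methoxymethoxy)phenyl}-1-[2-hydroxy-4-(methoxymethoxy)phenyl]prop-2-en-1-one
Conditions: KOH, EtOH/H2O, rt
Reagents that add atoms: none
Why: Claisen–Schmidt (crossed aldol) condensation of the methyl ketone enolate of 22 with the non-enolisable aldehyde gives the E-configured 2'-hydroxychalcone, while C-4 of the cyclohexene, the only other enolisable centre, is already in its stable configuration.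

Step 15
Reactants: 23 2'-hydroxychalcone
Product: 25 2-{3-[6-(Ar-carbonyl)-5-Ar-3-methyl-2-(trimethylsilyl)cyclohex-3-en-1-yl]-2,4-bis(methoxymethoxy)phenyl}-3-hydroxy-7-(methoxymethoxy)-4H-chromen-4-one, via flavanonol 24 (not isolated)
Conditions: H2O2 (30% aq.), NaOH, MeOH/THF, 0 °C → rt
Reagents that add atoms: hydrogen peroxide, OO
Why: Algar–Flynn–Oyamada reaction: alkaline hydrogen peroxide oxidises the enone and the phenoxide closes the pyranone to the flavanonol, which is oxidised on to the flavonol; ring A has no substituent next to the carbonyl, which favours flavonol over aurone, and the isolated allylsilane alkene does not react with nucleophilic peroxide.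

Step 16
Reactants: 25 heptakis-MOM flavonol allylsilane
Product: 26 CNP0190989.1: 2-{3-[(1R,5S,6R)-6-(2,4-dihydroxybenzoyl)-5-(2,4-dihydroxyphenyl)-3-methylcyclohex-2-en-1-yl]-2,4-dihydroxyphenyl}-3,7-dihydroxy-4H-chromen-4-one
Conditions: HCl (3 M in MeOH), THF, rt → 50 °C
Reagents that add atoms: none
Why: Acid-catalysed acetal cleavage frees all seven phenols, and protonation of the allylsilane at C-6 gives the tertiary, β-silyl-stabilised cation at C-1 that loses silicon (SE2' protodesilylation) to place the alkene at C-1=C-2, with C-3, C-4 and C-5 untouched.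

**Compound list**

1 | 2,4-dihydroxybenzaldehyde | O=Cc1ccc(O)cc1O | starting material
2 | 2,4-bis(methoxymethoxy)benzaldehyde | O=Cc1ccc(OCOC)cc1OCOC | intermediate
3 | 1-[(E)-2-iodoethenyl]-2,4-bis(methoxymethoxy)benzene | I/C=C/c1ccc(OCOC)cc1OCOC | intermediate
4 | trimethyl(prop-1-yn-1-yl)silane | CC#C[Si](C)(C)C | starting material
5 | 9-[(Z)-1-(trimethylsilyl)prop-1-en-2-yl]-9-borabicyclo[3.3.1]nonane | C/C(=C\[Si](C)(C)C)B1C2CCCC1CCC2 | intermediate (not isolated)
6 | [(1E,3E)-4-[2,4-bis(methoxymethoxy)phenyl]-2-methylbuta-1,3-dien-1-yl]trimethylsilane | C[Si](C)(C)/C=C(C)/C=C/c1ccc(OCOC)cc1OCOC | intermediate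
7 | 2,6-dihydroxybenzaldehyde | O=Cc1c(O)cccc1O | starting material
8 | dimethyl malonate | COC(=O)CC(=O)OC | starting material
9 | methyl 5-hydroxy-2-oxo-2H-chromene-3-carboxylate | COC(=O)C1=Cc2c(O)cccc2OC1=O | intermediate
10 | methyl 5-(methoxymethoxy)-2-oxo-2H-chromene-3-carboxylate | COC(=O)C1=Cc2c(OCOC)cccc2OC1=O | intermediate
11 | methyl 7-[2,4-bis(methoxymethoxy)phenyl]-1-(methoxymethoxy)-9-methyl-6-oxo-10-(trimethylsilyl)-6a,7,10,10a-tetrahydro-6H-benzo[c]chromene-6a-carboxylate; cis ring fusion, 7-aryl and 10-SiMe3 on the face of the lactone carbonyl and of arene carbon C-10b, CO2Me on the other face | C[Si](C)(C)[C@@H]1C(C)=C[C@H](c2ccc(OCOC)cc2OCOC)[C@]2(C(=O)OC)C(=O)Oc3cccc(OCOC)c3[C@H]12 | intermediate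
12 | 7-[2,4-bis(methoxymethoxy)phenyl]-1-(methoxymethoxy)-9-methyl-10-(trimethylsilyl)-6a,7,10,10a-tetrahydro-6H-benzo[c]chromen-6-one; all-cis (H-6a, H-7, H-10 and H-10a on one face) | C[Si](C)(C)[C@@H]1C(C)=C[C@H](c2ccc(OCOC)cc2OCOC)[C@@H]2C(=O)Oc3cccc(OCOC)c3[C@H]12 | intermediate
13 | 4-bromobenzene-1,3-diol (4-bromoresorcinol) | Oc1ccc(Br)c(O)c1 | starting material
14 | 1-bromo-2,4-bis(methoxymethoxy)benzene | COCOc1ccc(Br)c(OCOC)c1 | intermediate
15 | [2,4-bis(methoxymethoxy)phenyl]lithium | [Li]c1ccc(OCOC)cc1OCOC | intermediate (not isolated)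
16 | lithium 6,7-bis[2,4-bis(methoxymethoxy)phenyl]-1-(methoxymethoxy)-9-methyl-10-(trimethylsilyl)-6a,7,10,10a-tetrahydro-6H-benzo[c]chromen-6-olate; ring centres as in 12, hemiketal carbon (C-8) unspecified | C[Si](C)(C)[C@@H]1C(C)=C[C@H](c2ccc(OCOC)cc2OCOC)[C@@H]2C([O-])(c4ccc(OCOC)cc4OCOC)Oc3cccc(OCOC)c3[C@H]12.[Li+] | intermediate (not isolated)
17 | [2,4-bis(methoxymethoxy)phenyl]{2-[2,4-bis(methoxymethoxy)phenyl]-6-[2-hydroxy-6-(methoxymethoxy)phenyl]-4-methyl-5-(trimethylsilyl)cyclohex-3-en-1-yl}methanone; the four ring substituents at C-2 to C-5 all cis | C[Si](C)(C)[C@@H]1C(C)=C[C@H](c2ccc(OCOC)cc2OCOC)[C@H](C(=O)c2ccc(OCOC)cc2OCOC)[C@@H]1c3c(O)cccc3OCOC | intermediate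
18 | [2,4-bis(methoxymethoxy)phenyl]{2-[2,4-bis(methoxymethoxy)phenyl]-6-[2-hydroxy-6-(methoxymethoxy)phenyl]-4-methyl-5-(trimethylsilyl)cyclohex-3-en-1-yl}methanone; acyl group trans to both aryl groups, SiMe3 cis to ring B | C[Si](C)(C)[C@@H]1C(C)=C[C@H](c2ccc(OCOC)cc2OCOC)[C@@H](C(=O)c2ccc(OCOC)cc2OCOC)[C@@H]1c3c(O)cccc3OCOC | intermediate
19 | 3-{6-[2,4-bis(methoxymethoxy)benzoyl]-5-[2,4-bis(methoxymethoxy)phenyl]-3-methyl-2-(trimethylsilyl)cyclohex-3-en-1-yl}-2-hydroxy-4-(methoxymethoxy)benzaldehyde; ring configuration as in 18 | C[Si](C)(C)[C@@H]1C(C)=C[C@H](c2ccc(OCOC)cc2OCOC)[C@@H](C(=O)c2ccc(OCOC)cc2OCOC)[C@@H]1c3c(O)c(C=O)ccc3OCOC | intermediate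
20 | 3-{6-[2,4-bis(methoxymethoxy)benzoyl]-5-[2,4-bis(methoxymethoxy)phenyl]-3-methyl-2-(trimethylsilyl)cyclohex-3-en-1-yl}-2,4-bis(methoxymethoxy)benzaldehyde; ring configuration as in 18 | C[Si](C)(C)[C@@H]1C(C)=C[C@H](c2ccc(OCOC)cc2OCOC)[C@@H](C(=O)c2ccc(OCOC)cc2OCOC)[C@@H]1c3c(OCOC)c(C=O)ccc3OCOC | intermediate
21 | 1-(2,4-dihydroxyphenyl)ethan-1-one (2,4-dihydroxyacetophenone) | CC(=O)c1ccc(O)cc1O | starting material
22 | 1-[2-hydroxy-4-(methoxymethoxy)phenyl]ethan-1-one | CC(=O)c1ccc(OCOC)cc1O | intermediate
23 | (2E)-3-{3-[6-[2,4-bis(methoxymethoxy)benzoyl]-5-[2,4-bis(methoxymethoxy)phenyl]-3-methyl-2-(trimethylsilyl)cyclohex-3-en-1-yl]-2,4-bis(methoxymethoxy)phenyl}-1-[2-hydroxy-4-(methoxymethoxy)phenyl]prop-2-en-1-one; ring configuration as in 18 | C[Si](C)(C)[C@@H]1C(C)=C[C@H](c2ccc(OCOC)cc2OCOC)[C@@H](C(=O)c2ccc(OCOC)cc2OCOC)[C@@H]1c3c(OCOC)c(/C=C/C(=O)c4ccc(OCOC)cc4O)ccc3OCOC | intermediate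
24 | 2-{3-[6-[2,4-bis(methoxymethoxy)benzoyl]-5-[2,4-bis(methoxymethoxy)phenyl]-3-methyl-2-(trimethylsilyl)cyclohex-3-en-1-yl]-2,4-bis(methoxymethoxy)phenyl}-3-hydroxy-7-(methoxymethoxy)-2,3-dihydro-4H-chromen-4-one; 2,3-trans, the two new centres unspecified, ring configuration as in 18 | C[Si](C)(C)[C@@H]1C(C)=C[C@H](c2ccc(OCOC)cc2OCOC)[C@@H](C(=O)c2ccc(OCOC)cc2OCOC)[C@@H]1c3c(OCOC)c(C4Oc5cc(OCOC)ccc5C(=O)C4O)ccc3OCOC | intermediate (not isolated)
25 | 2-{3-[6-[2,4-bis(methoxymethoxy)benzoyl]-5-[2,4-bis(methoxymethoxy)phenyl]-3-methyl-2-(trimethylsilyl)cyclohex-3-en-1-yl]-2,4-bis(methoxymethoxy)phenyl}-3-hydroxy-7-(methoxymethoxy)-4H-chromen-4-one; ring configuration as in 18 | C[Si](C)(C)[C@@H]1C(C)=C[C@H](c2ccc(OCOC)cc2OCOC)[C@@H](C(=O)c2ccc(OCOC)cc2OCOC)[C@@H]1c3c(OCOC)c(-c4oc5cc(OCOC)ccc5c(=O)c4O)ccc3OCOC | intermediate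
26 | 2-{3-[(1R,5S,6R)-6-(2,4-dihydroxybenzoyl)-5-(2,4-dihydroxyphenyl)-3-methylcyclohex-2-en-1-yl]-2,4-dihydroxyphenyl}-3,7-dihydroxy-4H-chromen-4-one (CNP0190989.1); ring B at C-3 and aryl at C-5 cis, acyl at C-4 trans to both | CC1=C[C@@H](c2c(O)ccc(-c3oc4cc(O)ccc4c(=O)c3O)c2O)[C@H](C(=O)c2ccc(O)cc2O)[C@@H](c2ccc(O)cc2O)C1 | target

**Step count and risks**

Total: 16 steps. Longest linear sequence: 12 steps (1 → 2 → 3 → 6 → 11 → 12 → 17 → 18 → 19 → 20 → 23 → 25 → 26).

Step 6 (the key step). What may go wrong: the many ether oxygens compete with the dicarbonyl unit for copper so that turnover stalls, the electron-rich diene is oxidised or protodesilylated by the Lewis acid, or the facial and endo preferences are too low. Fallback: from 6 and 10 the cycloaddition is run without a metal, in toluene at 110 °C in a sealed tube with a trace of BHT, which is the established way of bringing coumarin-3-carboxylates and 2-methyl dienes together. This should give 11 as the racemate, that is, mixed with its mirror image, the enantiomer of 11 F1. The two are separated by preparative chromatography on a chiral stationary phase (amylose tris(3,5-dimethylphenylcarbamate)), F1 is set aside, and the route is rejoined at 11.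

Step 9. What may go wrong: the aryllithium acts as a base at C-4 of the congested lactone instead of adding, or the hemiketal opens in the flask and the ketone takes up a second aryl group. Fallback: from 12, the lactone is opened by the chloromagnesium amide made from MeNH(OMe)·HCl and i-PrMgCl (THF, −20 °C), which should give the phenolic N-methoxy-N-methylamide F2. Aryllithium 15 (2.5 equiv, THF, −78 → 0 °C; the first equivalent forms the phenoxide) then adds once, because the chelated tetrahedral intermediate holds until work-up, and the route is rejoined at 17.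

Step 16. What may go wrong: during the time that protodesilylation needs, the freed phenols react further under acid. A ring B hydroxyl may capture the C-1 cation (cyclic ether), the C-8 ketone may form a cyclic ketal or chromene with ring B, or released formaldehyde equivalents may alkylate the resorcinol rings. Fallback: from 25, silicon is removed first, while the phenols are still masked, with CSA in CH2Cl2 at 0 °C. This should give the silicon-free heptakis-MOM ether F3 with the alkene already at C-1=C-2. The MOM groups are then cleaved without protic acid by ZnBr2 and n-PrSH in CH2Cl2 at 0 °C, where the thiol takes up the methoxymethyl group, and the route ends at 26.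

**Further compounds**

F1 | step 6 | enantiomer of 11 (all four ring stereocentres inverted), formed with 11 as the racemate | C[Si](C)(C)[C@H]1C(C)=C[C@@H](c2ccc(OCOC)cc2OCOC)[C@@]2(C(=O)OC)C(=O)Oc3cccc(OCOC)c3[C@@H]12
F2 | step 9 | 2-[2,4-bis(methoxymethoxy)phenyl]-6-[2-hydroxy-6-(methoxymethoxy)phenyl]-N-methoxy-N,4-dimethyl-5-(trimethylsilyl)cyclohex-3-ene-1-carboxamide, all-cis | C[Si](C)(C)[C@@H]1C(C)=C[C@H](c2ccc(OCOC)cc2OCOC)[C@H](C(=O)N(C)OC)[C@@H]1c3c(O)cccc3OCOC
F3 | step 16 | 2-{3-[6-[2,4-bis(methoxymethoxy)benzoyl]-5-[2,4-bis(methoxymethoxy)phenyl]-3-methylcyclohex-2-en-1-yl]-2,4-bis(methoxymethoxy)phenyl}-3-hydroxy-7-(methoxymethoxy)-4H-chromen-4-one, configuration as in 26 | CC1=C[C@@H](c2c(OCOC)ccc(-c3oc4cc(OCOC)ccc4c(=O)c3O)c2OCOC)[C@H](C(=O)c2ccc(OCOC)cc2OCOC)[C@@H](c2ccc(OCOC)cc2OCOC)C1
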